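## Structural features

Compound 13 is a 1-aryl-1,2-dihydronaphthalene lignan. Ring A is a benzene ring with methoxy groups at C6, C7 and C8, fused through C4a and C8a to ring B (C1–C4), which holds a C3=C4 double bond conjugated with ring A. C1 carries a 3,4-dimethoxyphenyl ring and lies peri to the C8 methoxy group; C2 carries the hydroxymethyl carbon C9 and C3 the hydroxymethyl carbon C10. The only stereocentres are the neighbouring methines C1 (R) and C2 (S), with the aryl group and C9 trans on ring B. The dihydronaphthalene is fragile: C2–H is allylic, so the double bond can migrate or the ring can aromatise. The C10 hydroxyl is allylic and conjugated through C3=C4 to the electron-rich ring A, so it ionises in acid, and five aryl methyl ethers exclude strong Lewis acids and oxidants. The real difficulty is absolute control at two adjacent all-carbon stereocentres, C1 being flanked by two similar electron-rich aryl groups with no heteroatom handle. The key step exploits two facts. C1 is bonded to C8a (methoxy groups ortho at C8 and para at C6) and to the dimethoxyphenyl ring (para methoxy), so an oxygen leaving group there ionises to a stabilised planar cation. C2 is the α-carbon of C9, so with C9 as an aldehyde a chiral enamine makes C2 nucleophilic, and joining C1 to C2 closes ring B.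

## Logic of the disconnections

13 from 12: no skeletal bond is cut. The two primary alcohols are traced back to a C9 aldehyde and a C10 methyl ester. C9 must be an aldehyde so that an amine can activate C2. C10 is kept as an ester because a free C10 hydroxyl next to the C9 aldehyde would close to a five-membered lactol, which under the acid of the key step dehydrates and aromatises irreversibly to a furan; an allylic C10–O bond would also be a second ionisable site. The gain is a one-step end game. The demand is that hydride reaches the aldehyde before C2 epimerises and reduces the enoate in the 1,2 sense.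

12 from 11: the C1–C2 bond is cut. This opens ring B and removes both stereocentres, leaving an acyclic aldehyde whose only stereocentre (C1) is racemic and is erased on ionisation. The C1 oxygen is carried as a methyl ether rather than a hydroxyl: it ionises to the same cation, but cannot form a cyclic hemiacetal with a neighbouring carbonyl, cannot add to an acrylate, and is not oxidised when C9 is raised to the aldehyde. The demand on the forward step is ionisation at C1 only, reaction at the α-carbon, and control of both new centres. The stereodescriptors were re-derived from the target: C1 is R, C2 is S, trans, and the alkene of 11 must be E so that ring A is cis to C2.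

11 from 9 through 10: no skeletal bond is cut; only the oxidation level of C9 changes (acid, alcohol, aldehyde). The half-ester 9 already has the acid on the C2 arm and the ester on C3, which is exactly the differentiation needed. The demand is reduction of the acid beside a conjugated ester, and an oxidation that does not move C3=C4.

9 from 7 and 8: the C3=C4 double bond is cut. A Stobbe condensation brings in C3, C2, C9 and C10 in one step from a commercial diester, places ring A cis to the C2 arm, and differentiates the two carboxyl carbons. The demand is a base-stable C1 substituent without a nucleophilic oxygen. A free C1 alkoxide would add to the new acrylate to give a dihydroisobenzofuran, and the free ortho-hydroxybenzyl aldehyde would exist as a lactol that dehydrates to an isobenzofuran.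

7 from 2 and 3 through 6, 5 and 4: 7 comes from 6 by acetal hydrolysis. 6 is cut at C1–C8a (and at O–CH3), an aryllithium adding to the aldehyde carbon of 3. This reduces the diarylmethyl unit to two simple aromatic aldehydes. The demands are a masked ring A aldehyde during lithiation, and methylation of the alkoxide before any acid is applied.

2 from 1: the acetal C–O bonds are cut. The dimethyl acetal is chosen because it hydrolyses under acid far milder than that needed to ionise C1.

## Other disconnections considered

Alternative 1: The cut runs through C2–C3 and C1–C8a, with an ether oxygen joining C9 and C10 as a temporary tether. A chiral bisphosphine complex L*(AuCl)2 activated with AgSbF6 (monovalent gold) would coordinate the alkyne of the enyne ether 5-(3-{[(2Z)-3-(3,4-dimethoxyphenyl)prop-2-en-1-yl]oxy}prop-1-yn-1-yl)-1,2,3-trimethoxybenzene A1. The alkene carbon C2 would add to C3 in a 5-exo-dig closure, and the benzylic cation at C1 would be captured by an ortho carbon of the trimethoxyphenyl ring. The product would be (3aS,4R)-4-(3,4-dimethoxyphenyl)-5,6,7-trimethoxy-1,3,3a,4-tetrahydronaphtho[2,3-c]furan A2.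
- In favour: two C–C bonds, ring B and both stereocentres arise in one catalytic step from an achiral ether needing about three steps. The arene closure has no regiochemical question, since both ortho positions are equivalent. C9 and C10 are already at the alcohol level. The reaction class is established. On step count to the bicyclic core and on precedent it is better than the chosen plan.
- Against: if the cyclopropyl gold carbene opens with inversion, the alkyne carbon and the arene add to opposite faces of the alkene, so the trans relation of 13 would need the (Z)-alkene of A1. The very electron-rich benzylic cation may open fully and lose that link. A linear two-coordinate gold centre holds its ligand far from the reacting carbons, so absolute control is uncertain. Above all, A2 is not 13: the tether must be removed by net hydrolysis of a dialkyl ether, and reagents that do this also attack the aryl methyl ethers and the styrene.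
- Comparison: both plans pass through a C1 cation stabilised by the dimethoxyphenyl ring, but here C8a is the nucleophile and the end game is the weak part, whereas 12 is one reduction from 13. It is better to the core and worse from the core to the target.

Alternative 2: The cut removes the pendant aryl group from C1 and breaks C1–C2. Zerovalent palladium (Pd2(dba)3, a chiral phosphine, LiOtBu) would insert into 4-bromo-1,2-dimethoxybenzene A4. The diazo compound released by base from the hydrazone dimethyl (2E)-2-[(3,4,5-trimethoxy-2-{[2-(4-methylbenzenesulfonyl)hydrazinylidene]methyl}phenyl)methylidene]butanedioate A3 would give a palladium carbene at C1. Aryl migration would form the C1–aryl bond, and the C2 carbanion of the succinate arm would attack the η3-diarylmethyl palladium to close ring B. The product would be dimethyl (1R,2S)-1-(3,4-dimethoxyphenyl)-6,7,8-trimethoxy-1,2-dihydronaphthalene-2,3-dicarboxylate A5.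
- In favour: it is convergent and the pendant ring enters last from a simple bromide. A5 has no aldehyde and is less prone to epimerisation than 12, which is better. One hydride reduction takes A5 to 13, which is equal to the chosen end game. The succinate arm needs no differentiation of its two carboxyl groups, which is better than the acid-to-aldehyde adjustment of the chosen route.
- Against: the aryl diazo group sits next to an acrylate, so intramolecular dipolar cycloaddition or cyclopropanation may outrun carbene transfer to palladium. Hot alkoxide can shift the C3=C4 bond or aromatise the product. A chiral ligand must distinguish two similar aryl groups on the η3 fragment, and C2 would be set only by equilibration. Ring A needs two ortho carbonyl-level carbons, which costs about as many steps as the chosen route to 7.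
- Comparison: the bond set overlaps with the chosen plan (C1–C2 closes ring B in both) and the step count is similar. Stereocontrol rests on an untested metal-centred step instead of a face-shielded enamine, and the thermal basic conditions are harsher on the dihydronaphthalene.

Alternative 3: The cut removes ring A at C4–C4a and C1–C8a. The aryne released with CsF from 3,4,5-trimethoxy-2-(trimethylsilyl)phenyl trifluoromethanesulfonate A6 would add the chiral amino diene (2S)-1-[(3Z)-3-({[tert-butyl(dimethyl)silyl]oxy}methyl)-4-(3,4-dimethoxyphenyl)buta-1,3-dien-2-yl]-2-(methoxymethyl)pyrrolidine A7 (or its antipode) in a Diels–Alder sense. Hydrolysis of the enamine would give (3R,4R)-3-({[tert-butyl(dimethyl)silyl]oxy}methyl)-4-(3,4-dimethoxyphenyl)-5,6,7-trimethoxy-3,4-dihydronaphthalen-2(1H)-one A8.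
- In favour: ring A arrives as one simple fragment. The regiochemistry is well founded, because the nucleophilic enamine terminus C4 should bond to the aryne carbon remote from the neighbouring methoxy group, which places C1 next to C8; this is a real strength. No cation chemistry is involved. C2 can settle trans by enolisation, which is equal to the chosen plan.
- Against: the chiral amine is stoichiometric. Facial control at C1 must come from a remote pyrrolidine centre in an early transition state of a very reactive aryne, and ene reaction or arylation of the enamine can compete. A8 has a ketone at C3 where 13 needs an sp2 carbon bearing C10, so triflation toward C4, palladium-catalysed methoxycarbonylation, ester reduction and desilylation must follow. The β-silyloxy ketone can eliminate, and A6 and A7 each need several steps.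
- Comparison: this alternative is clearly longer than the chosen plan and is weaker on absolute stereocontrol; its regiochemical logic is equally sound.

Key step: step 7

Remark on the chemistry (assumption): C10 is carried through the key step as a methyl ester and the C1 oxygen as a methyl ether. Both are treated as spectator and protecting groups on the unchanged carbon skeletons of precursor 11 and product 12, and the leaving group at C1 is therefore methanol.

## Route

Step 1
Reactants: 1 2-bromo-3,4,5-trimethoxybenzaldehyde
Product: 2 2-bromo-1-(dimethoxymethyl)-3,4,5-trimethoxybenzene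
Conditions: HC(OMe)3, MeOH, TsOH·H2O (cat.), 50 °C; Et3N quench
Reagents that add atoms: trimethyl orthoformate, COC(OC)OC; methanol, CO
Why: Acid-catalysed acetalisation with the orthoformate as water scavenger masks the aldehyde for the bromine–lithium exchange; the dimethyl acetal is chosen because it is later removed under acid too mild to ionise C1.

Step 2
Reactants: 2 2-bromo-1-(dimethoxymethyl)-3,4,5-trimethoxybenzene; 3 3,4-dimethoxybenzaldehyde (veratraldehyde)
Product: 6 1-(dimethoxymethyl)-2-[(3,4-dimethoxyphenyl)(methoxy)methyl]-3,4,5-trimethoxybenzene (racemic), via aryllithium 4 (not isolated), via lithium alkoxide 5 (not isolated)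
Conditions: n-BuLi, THF, −78 °C; then 3, −78 → 0 °C; then MeI, DMPU, 0 °C → rt; aq. NaHCO3
Reagents that add atoms: iodomethane, CI
Why: Bromine–lithium exchange at −78 °C is faster than attack on the acetal, and 1,2-addition of the aryllithium to 3 forms the C1–C8a bond. Williamson O-methylation of the alkoxide in the same flask fixes C1 as a methyl ether; C1 is racemic, which is irrelevant because it is ionised in step 7.

Step 3
Reactants: 6 1-(dimethoxymethyl)-2-[(3,4-dimethoxyphenyl)(methoxy)methyl]-3,4,5-trimethoxybenzene
Product: 7 2-[(3,4-dimethoxyphenyl)(methoxy)methyl]-3,4,5-trimethoxybenzaldehyde (racemic)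
Conditions: pyridinium p-toluenesulfonate (10 mol%), acetone/H2O 10:1, rt; NaHCO3 quench
Reagents that add atoms: water, O
Why: Acetal hydrolysis through the oxocarbenium ion is expected to be far faster at this acidity than ionisation of the diarylmethyl ether, and the methyl ether cannot close onto the freed aldehyde as a lactol.

Step 4
Reactants: 7 2-[(3,4-dimethoxyphenyl)(methoxy)methyl]-3,4,5-trimethoxybenzaldehyde; 8 dimethyl succinate
Product: 9 (E)-4-{2-[(3,4-dimethoxyphenyl)(methoxy)methyl]-3,4,5-trimethoxyphenyl}-3-(methoxycarbonyl)but-3-enoic acid
Conditions: tBuOK, tBuOH, 60 °C; then cold 1 M HCl to pH 3, EtOAc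
Reagents that add atoms: none
Why: Stobbe condensation: the succinate enolate adds to the aldehyde, the alkoxide closes to a paraconic lactone, and E1cB opening gives the half-ester with the acid on the C2 arm (C9) and the ester on C3 (C10). The aryl group avoids the ester, so the (E)-alkene with ring A cis to C2 is the usual product, and the C1 methyl ether is inert to the base.

Step 5
Reactants: 9 (E)-4-{2-[(3,4-dimethoxyphenyl)(methoxy)methyl]-3,4,5-trimethoxyphenyl}-3-(methoxycarbonyl)but-3-enoic acid
Product: 10 methyl (E)-2-({2-[(3,4-dimethoxyphenyl)(methoxy)methyl]-3,4,5-trimethoxyphenyl}methylidene)-4-hydroxybutanoate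
Conditions: BH3·SMe2, THF, 0 °C → rt; MeOH, then water
Reagents that add atoms: none
Why: Chemoselective borane reduction of a carboxylic acid through its acyloxyborane, which is much faster than attack on the conjugated ester or hydroboration of the trisubstituted, ester-bearing alkene; the crude alcohol is used at once to avoid lactonisation.

Step 6
Reactants: 10 methyl (E)-2-({2-[(3,4-dimethoxyphenyl)(methoxy)methyl]-3,4,5-trimethoxyphenyl}methylidene)-4-hydroxybutanoate
Product: 11 methyl (E)-2-({2-[(3,4-dimethoxyphenyl)(methoxy)methyl]-3,4,5-trimethoxyphenyl}methylidene)-4-oxobutanoate (racemic at C1)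
Conditions: Dess–Martin periodinane, NaHCO3, CH2Cl2, 0 °C → rt; used at once
Reagents that add atoms: none
Why: Dess–Martin oxidation of the only free alcohol (C1 is an ether and cannot be oxidised to a benzophenone); the bicarbonate buffer keeps the β,γ-unsaturated aldehyde from isomerising into conjugation.

Step 7
Reactants: 11 methyl (E)-2-({2-[(3,4-dimethoxyphenyl)(methoxy)methyl]-3,4,5-trimethoxyphenyl}methylidene)-4-oxobutanoate
Product: 12 methyl (1R,2S)-1-(3,4-dimethoxyphenyl)-2-formyl-6,7,8-trimethoxy-1,2-dihydronaphthalene-3-carboxylate
Conditions: (S)-α,α-diphenylprolinol trimethylsilyl ether (20 mol%), CF3CO2H (40 mol%), CH2Cl2/(CF3)2CHOH 9:1, 0.02 M, 0 °C; aq. NaHCO3, crude used at once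
Reagents that add atoms: none
Why: Proposed new method: CF3CO2H in the ionising medium converts the C1 methyl ether of either enantiomer of 11 into one planar diarylmethyl cation (stabilised by the C8 and C6 methoxy groups of ring A and the para methoxy of the pendant ring), while the amine condenses with the C9 aldehyde to the (E)-dienamine N–C9=C2–C3=C4; C2 attacks C1, and the iminium ion is hydrolysed by the water released in the condensation, so the catalyst turns over and methanol is the only by-product. The closest known reactions are the enamine-catalysed SN1-type α-alkylation of aldehydes with diarylmethanols and the aminocatalytic 1,6-addition of aldehydes to para-quinone methides, both intermolecular; a ring-forming closure through a dienamine has not been shown. Ring B closes in a 6-exo-trig mode with respect to the enamine C9=C2 bond (the cationic C1 is the trigonal acceptor and the enamine π bond stays outside the ring), and attack from the γ-carbon C4 is excluded because it would give a four-membered ring. C2 is controlled by the catalyst: the CPh2OSiMe3 group covers one face of the (E)-s-trans enamine, and bond formation on the open face should give 2S with the (S)-amine. C1 is controlled by the cyclic transition state: the dimethoxyphenyl group should sit pseudo-axial, away from the C8 methoxy and anti to the C9 aminovinyl group, which gives the trans (1R) product; because epimerisation at C2 through the enamine can only move a cis adduct to trans, the final enantiomeric purity rests on this face selection at C1. The step needs ionisation at C1 only, α- over γ-reactivity, and cyclisation faster than intermolecular Friedel–Crafts attack on the electron-rich rings; the substrate secures these by carrying C10 as an ester (no second ionisable C–O bond and no hydroxyl that could trap C9 as a lactol and aromatise to a furan), by the (E)-alkene that holds ring A cis to C2, and by high dilution.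

Step 8
Reactants: 12 methyl (1R,2S)-1-(3,4-dimethoxyphenyl)-2-formyl-6,7,8-trimethoxy-1,2-dihydronaphthalene-3-carboxylate
Product: 13 [(1R,2S)-1-(3,4-dimethoxyphenyl)-6,7,8-trimethoxy-1,2-dihydronaphthalene-2,3-diyl]dimethanol
Conditions: iBu2AlH (5 equiv), CH2Cl2, −78 → 0 °C; aq. potassium sodium tartrate
Reagents that add atoms: none
Why: Hydride reduction: the aldehyde is reduced at −78 °C before C2 can epimerise, and the conjugated ester is reduced in the 1,2 sense to the allylic alcohol; neither stereocentre is touched.

## Compound list

1 | 2-bromo-3,4,5-trimethoxybenzaldehyde | COc1cc(C=O)c(Br)c(OC)c1OC | starting material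
2 | 2-bromo-1-(dimethoxymethyl)-3,4,5-trimethoxybenzene | COc1cc(C(OC)OC)c(Br)c(OC)c1OC | intermediate
3 | 3,4-dimethoxybenzaldehyde (veratraldehyde) | COc1ccc(C=O)cc1OC | starting material
4 | [2-(dimethoxymethyl)-4,5,6-trimethoxyphenyl]lithium | COc1cc(C(OC)OC)c([Li])c(OC)c1OC | intermediate (not isolated)
5 | lithium (3,4-dimethoxyphenyl)[2-(dimethoxymethyl)-4,5,6-trimethoxyphenyl]methanolate, racemic | [Li+].[O-]C(c1ccc(OC)c(OC)c1)c1c(C(OC)OC)cc(OC)c(OC)c1OC | intermediate (not isolated)
6 | 1-(dimethoxymethyl)-2-[(3,4-dimethoxyphenyl)(methoxy)methyl]-3,4,5-trimethoxybenzene, racemic | COc1ccc(C(OC)c2c(C(OC)OC)cc(OC)c(OC)c2OC)cc1OC | intermediate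
7 | 2-[(3,4-dimethoxyphenyl)(methoxy)methyl]-3,4,5-trimethoxybenzaldehyde, racemic | COc1ccc(C(OC)c2c(C=O)cc(OC)c(OC)c2OC)cc1OC | intermediate
8 | dimethyl succinate | COC(=O)CCC(=O)OC | starting material
9 | (E)-4-{2-[(3,4-dimethoxyphenyl)(methoxy)methyl]-3,4,5-trimethoxyphenyl}-3-(methoxycarbonyl)but-3-enoic acid, racemic at C1 | COc1ccc(C(OC)c2c(/C=C(/C(=O)OC)CC(=O)O)cc(OC)c(OC)c2OC)cc1OC | intermediate
10 | methyl (E)-2-({2-[(3,4-dimethoxyphenyl)(methoxy)methyl]-3,4,5-trimethoxyphenyl}methylidene)-4-hydroxybutanoate, racemic at C1 | COc1ccc(C(OC)c2c(/C=C(/C(=O)OC)CCO)cc(OC)c(OC)c2OC)cc1OC | intermediate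
11 | methyl (E)-2-({2-[(3,4-dimethoxyphenyl)(methoxy)methyl]-3,4,5-trimethoxyphenyl}methylidene)-4-oxobutanoate, racemic at C1 | COc1ccc(C(OC)c2c(/C=C(/C(=O)OC)CC=O)cc(OC)c(OC)c2OC)cc1OC | intermediate (key-step precursor)
12 | methyl (1R,2S)-1-(3,4-dimethoxyphenyl)-2-formyl-6,7,8-trimethoxy-1,2-dihydronaphthalene-3-carboxylate | COc1ccc([C@@H]2c3c(cc(OC)c(OC)c3OC)C=C(C(=O)OC)[C@H]2C=O)cc1OC | intermediate (key-step product)
13 | [(1R,2S)-1-(3,4-dimethoxyphenyl)-6,7,8-trimethoxy-1,2-dihydronaphthalene-2,3-diyl]dimethanol | COc1ccc([C@@H]2c3c(cc(OC)c(OC)c3OC)C=C(CO)[C@H]2CO)cc1OC | target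

## Step count and least certain steps

Total step count: 8. Longest linear sequence: 8 steps (1 to 13); 3 and 8 enter as single reagents.

**Step 7 (key step).** Several things may go wrong.
- Ionisation at C1 may be too slow at an acid level the enamine tolerates, or the amine may be alkylated by the cation.
- Protonation of the dienamine at C4 may move the aldehyde into conjugation and scramble the alkene geometry.
- Facial selection at C1 may be poor, and cis material would then epimerise at C2 to the wrong enantiomer.
- Intermolecular Friedel–Crafts alkylation may give oligomers.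
- The C3=C4 bond of the product may migrate, or the ring may aromatise.

The fallback uses a chiral auxiliary in known titanium-enolate chemistry; it sets out from 9 and returns at 12. Acid 9 would be coupled (EDC·HCl, DMAP, CH2Cl2) with (4S)-4-(propan-2-yl)-1,3-thiazolidine-2-thione to give methyl (E)-2-({2-[(3,4-dimethoxyphenyl)(methoxy)methyl]-3,4,5-trimethoxyphenyl}methylidene)-4-oxo-4-[(4S)-4-(propan-2-yl)-2-sulfanylidene-1,3-thiazolidin-3-yl]butanoate F1. TiCl4 and iPr2NEt in CH2Cl2 at −78 °C would form the chelated chlorotitanium (Z)-enolate. The Lewis acid (with BF3·OEt2 added if needed) would ionise the C1 methyl ether, and the enolate carbon C2 would close onto C1 on the face away from the isopropyl group. This SN1 alkylation of such enolates with diarylmethyl methyl ethers is known intermolecularly, and by the same facial argument the (S)-auxiliary should give 2S. The product would be methyl (1R,2S)-1-(3,4-dimethoxyphenyl)-6,7,8-trimethoxy-2-{[(4S)-4-(propan-2-yl)-2-sulfanylidene-1,3-thiazolidin-3-yl]carbonyl}-1,2-dihydronaphthalene-3-carboxylate F2. One equivalent of iBu2AlH at −78 °C would cleave the thioimide of F2 to aldehyde 12, which continues with step 8.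

**Step 2.** O-Methylation of the hindered lithium alkoxide may be incomplete, and the aryllithium may be butylated by the 1-bromobutane formed in the exchange. The fallback sets out from 2 and 3 and returns at 6. The alkoxide 5 would be quenched with water and the carbinol (3,4-dimethoxyphenyl)[2-(dimethoxymethyl)-4,5,6-trimethoxyphenyl]methanol F3 isolated. F3 would then be stirred in MeOH with HC(OMe)3 and a trace of pyridinium p-toluenesulfonate. This exchanges the hydroxyl for methoxyl by an SN1 path (cation capture by solvent instead of alkoxide alkylation); the orthoformate removes water and returns any cyclic acetal formed with the neighbouring acetal carbon to the open form 6.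

**Step 3.** The C1 methyl ether may be lost by acid ionisation, or by participation of its oxygen in the oxocarbenium ion; this would lead to the cyclic lactol and to isobenzofuran-type decomposition. The fallback avoids acid altogether; it sets out from 1 and returns at 7.
- NaBH4 in MeOH would reduce 1 to (2-bromo-3,4,5-trimethoxyphenyl)methanol F4.
- iPr3SiCl and imidazole would give [(2-bromo-3,4,5-trimethoxyphenyl)methoxy]tri(propan-2-yl)silane F5.
- n-BuLi, then 3, then MeI/DMPU as in step 2 would give ({2-[(3,4-dimethoxyphenyl)(methoxy)methyl]-3,4,5-trimethoxyphenyl}methoxy)tri(propan-2-yl)silane F6. The bulky silyl group and −78 °C are chosen to suppress 1,4-migration of silicon from oxygen to the lithiated carbon.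
- Bu4NF in THF would give {2-[(3,4-dimethoxyphenyl)(methoxy)methyl]-3,4,5-trimethoxyphenyl}methanol F7.
- MnO2 in CH2Cl2 would oxidise the benzylic alcohol of F7 to 7.

**Step 5.** The hydroxy ester may lactonise onto the C10 ester, giving an arylidene butyrolactone that cannot be oxidised to 11, and borane may add to the alkene. The fallback avoids the alcohol stage; it sets out from 9 and returns at 11. Acid 9 would be converted (EtSH, EDC·HCl, DMAP, CH2Cl2) into methyl (E)-2-({2-[(3,4-dimethoxyphenyl)(methoxy)methyl]-3,4,5-trimethoxyphenyl}methylidene)-4-(ethylsulfanyl)-4-oxobutanoate F8. A Fukuyama reduction (Et3SiH, Pd/C, acetone, rt) would take F8 directly to aldehyde 11, so that 10 and step 6 are bypassed.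

## Further compounds

F1 | step 7 | methyl (E)-2-({2-[(3,4-dimethoxyphenyl)(methoxy)methyl]-3,4,5-trimethoxyphenyl}methylidene)-4-oxo-4-[(4S)-4-(propan-2-yl)-2-sulfanylidene-1,3-thiazolidin-3-yl]butanoate | COc1ccc(C(OC)c2c(/C=C(/C(=O)OC)CC(=O)N3[C@@H](C(C)C)CSC3=S)cc(OC)c(OC)c2OC)cc1OC
F2 | step 7 | methyl (1R,2S)-1-(3,4-dimethoxyphenyl)-6,7,8-trimethoxy-2-{[(4S)-4-(propan-2-yl)-2-sulfanylidene-1,3-thiazolidin-3-yl]carbonyl}-1,2-dihydronaphthalene-3-carboxylate | COc1ccc([C@@H]2c3c(cc(OC)c(OC)c3OC)C=C(C(=O)OC)[C@H]2C(=O)N4[C@@H](C(C)C)CSC4=S)cc1OC
F3 | step 2 | (3,4-dimethoxyphenyl)[2-(dimethoxymethyl)-4,5,6-trimethoxyphenyl]methanol, racemic | COc1ccc(C(O)c2c(C(OC)OC)cc(OC)c(OC)c2OC)cc1OC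
F4 | step 3 | (2-bromo-3,4,5-trimethoxyphenyl)methanol | COc1cc(CO)c(Br)c(OC)c1OC
F5 | step 3 | [(2-bromo-3,4,5-trimethoxyphenyl)methoxy]tri(propan-2-yl)silane | COc1cc(CO[Si](C(C)C)(C(C)C)C(C)C)c(Br)c(OC)c1OC
F6 | step 3 | ({2-[(3,4-dimethoxyphenyl)(methoxy)methyl]-3,4,5-trimethoxyphenyl}methoxy)tri(propan-2-yl)silane, racemic | COc1ccc(C(OC)c2c(CO[Si](C(C)C)(C(C)C)C(C)C)cc(OC)c(OC)c2OC)cc1OC
F7 | step 3 | {2-[(3,4-dimethoxyphenyl)(methoxy)methyl]-3,4,5-trimethoxyphenyl}methanol, racemic | COc1ccc(C(OC)c2c(CO)cc(OC)c(OC)c2OC)cc1OC
F8 | step 5 | methyl (E)-2-({2-[(3,4-dimethoxyphenyl)(methoxy)methyl]-3,4,5-trimethoxyphenyl}methylidene)-4-(ethylsulfanyl)-4-oxobutanoate, racemic at C1 | COc1ccc(C(OC)c2c(/C=C(/C(=O)OC)CC(=O)SCC)cc(OC)c(OC)c2OC)cc1OC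
A1 | alternative 1 | 5-(3-{[(2Z)-3-(3,4-dimethoxyphenyl)prop-2-en-1-yl]oxy}prop-1-yn-1-yl)-1,2,3-trimethoxybenzene | COc1ccc(/C=C\COCC#Cc2cc(OC)c(OC)c(OC)c2)cc1OC
A2 | alternative 1 | (3aS,4R)-4-(3,4-dimethoxyphenyl)-5,6,7-trimethoxy-1,3,3a,4-tetrahydronaphtho[2,3-c]furan | COc1ccc([C@@H]2c3c(cc(OC)c(OC)c3OC)C=C4[C@H]2COC4)cc1OC
A3 | alternative 2 | dimethyl (2E)-2-[(3,4,5-trimethoxy-2-{[2-(4-methylbenzenesulfonyl)hydrazinylidene]methyl}phenyl)methylidene]butanedioate | COc1cc(/C=C(/C(=O)OC)CC(=O)OC)c(C=NNS(=O)(=O)c2ccc(C)cc2)c(OC)c1OC
A4 | alternative 2 | 4-bromo-1,2-dimethoxybenzene | COc1ccc(Br)cc1OC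
A5 | alternative 2 | dimethyl (1R,2S)-1-(3,4-dimethoxyphenyl)-6,7,8-trimethoxy-1,2-dihydronaphthalene-2,3-dicarboxylate | COc1ccc([C@@H]2c3c(cc(OC)c(OC)c3OC)C=C(C(=O)OC)[C@H]2C(=O)OC)cc1OC
A6 | alternative 3 | 3,4,5-trimethoxy-2-(trimethylsilyl)phenyl trifluoromethanesulfonate | COc1cc(OS(=O)(=O)C(F)(F)F)c([Si](C)(C)C)c(OC)c1OC
A7 | alternative 3 | (2S)-1-[(3Z)-3-({[tert-butyl(dimethyl)silyl]oxy}methyl)-4-(3,4-dimethoxyphenyl)buta-1,3-dien-2-yl]-2-(methoxymethyl)pyrrolidine | C=C(N1CCC[C@H]1COC)/C(CO[Si](C)(C)C(C)(C)C)=C/c1ccc(OC)c(OC)c1
A8 | alternative 3 | (3R,4R)-3-({[tert-butyl(dimethyl)silyl]oxy}methyl)-4-(3,4-dimethoxyphenyl)-5,6,7-trimethoxy-3,4-dihydronaphthalen-2(1H)-one | COc1ccc([C@@H]2c3c(cc(OC)c(OC)c3OC)CC(=O)[C@H]2CO[Si](C)(C)C(C)(C)C)cc1OC
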